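**Retrosynthetic overview**

1. Target 29 ⇐ hydroxy acetate 28 by CH2 transfer to C4=C6 (cyclopropane, last ring); the butenolide ⇐ enol triflate of a C2/C3 β-keto ester by Stille hydroxymethylation and lactonisation.
2. Feature used: in the eight-membered ring (C1, C2, C3, C4, C6, C7, C8, C9) the pair C3–C4, with the lactone carbonyl carbon on C3, lies between C2 and C6. Removing it and joining C2 to C6 leaves a cyclohexanone (C1, C2, C6, C7, C8, C9) that already holds C1, C7, C9 and C1′.
3. Eight-membered ring ⇐ six-membered ring: [2+2] of the C2=C6 trimethylsilyl enol ether 18 with ethyl propiolate (C6–C4 and C2–C3 formed), then 4π opening of the cyclobutene (C2–C6 cleaved).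
4. 18 ⇐ C6=C7 enone 17 by Me2CuLi/TMSCl (sets C7, fixes the enol ether regiochemistry) ⇐ cis-fused γ-lactone 12 (O on C9, C2′ as C=O), alkylated on its convex face (C1′) ⇐ enone ketal 1 by oxazaborolidine reduction, Eschenmoser–Claisen rearrangement (C1) and iodolactonisation (C9).
5. Ring order: cyclohexane (from 1) → temporary γ-lactone → transient cyclobutene → cyclooctadiene → butenolide → cyclopropane.

Key step: step 12

Remark on labels: C1 = ring CH carrying the side chain; C2=C3 = butenolide alkene (C2 bears the lactone OCH2, C3 the lactone C=O); C4–C5–C6 = cyclopropane (C5 = CH2); C7 = CHMe; C8 = CH2; C9 = CHOH; C1′ = side-chain CH; C2′ = CH2OAc. TBS = tert-butyldimethylsilyl, TBSO = its ether oxygen, TMS = trimethylsilyl.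
Assumption: in the oxazaborolidine reduction of enone 1 the alkenyl arm behaves as the large substituent, as is usual for cyclic enones, so the (R)-catalyst gives the (S)-alcohol.

**Route**

Step 1
Reactants: 1 1,4-dioxaspiro[4.5]dec-6-en-8-one
Product: 2 (8S)-1,4-dioxaspiro[4.5]dec-6-en-8-ol
Conditions: (R)-1-methyl-3,3-diphenyltetrahydro-1H,3H-pyrrolo[1,2-c][1,3,2]oxazaborole (10 mol%), catecholborane, toluene, −78 °C
Reagents that add atoms: none
Why: Corey–Bakshi–Shibata reduction of a cyclic enone, in which the (R)-oxazaborolidine should deliver hydride to the face that gives the (S)-allylic alcohol at C8, the centre from which all others are relayed; catecholborane at low temperature avoids hydroboration of the alkene.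

Step 2
Reactants: 2 (8S)-1,4-dioxaspiro[4.5]dec-6-en-8-ol; 3 N,N-dimethylacetamide dimethyl acetal
Product: 5 N,N-dimethyl-2-[(6S)-1,4-dioxaspiro[4.5]dec-7-en-6-yl]acetamide, via ketene N,O-acetal 4 (not isolated)
Conditions: xylene, 140 °C, methanol distilled off
Reagents that add atoms: none
Why: Eschenmoser–Claisen rearrangement, in which alkoxide exchange and loss of methanol give ketene N,O-acetal 4, whose suprafacial [3,3] shift transfers the C8–O chirality to the new C1–C1′ bond on the same ring face (C1 S) under neutral conditions that spare the dioxolane.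

Step 3
Reactants: 5 N,N-dimethyl-2-[(6S)-1,4-dioxaspiro[4.5]dec-7-en-6-yl]acetamide
Product: 7 (3aS,7R,7aR)-7-iodohexahydro-3H-spiro[1-benzofuran-4,2'-[1,3]dioxolan]-2-one, via iminium lactone iodide 6 (not isolated)
Conditions: I2, NaHCO3, THF/H2O, 0 °C → rt
Reagents that add atoms: iodine, II; water, O
Why: Iodolactonisation of a γ,δ-unsaturated dimethylamide, in which the amide oxygen opens the iodonium ion at the nearer carbon C9 in a 5-exo closure that can only be cis on the six-membered ring, so C9–O is set cis to the C1–C1′ bond and water hydrolyses iminium 6 to the lactone.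

Step 4
Reactants: 7 (3aS,7R,7aR)-7-iodohexahydro-3H-spiro[1-benzofuran-4,2'-[1,3]dioxolan]-2-one
Product: 8 (3aS,7aS)-hexahydro-3H-spiro[1-benzofuran-4,2'-[1,3]dioxolan]-2-one
Conditions: Bu3SnH, azobisisobutyronitrile (cat.), toluene, 80 °C
Reagents that add atoms: none
Why: Radical-chain hydrodeiodination of a secondary iodide, which leaves lactone and ketal untouched and removes the unwanted C8 centre.

Step 5
Reactants: 9 5-bromo-2-methylpent-2-ene
Product: 10 5-iodo-2-methylpent-2-ene
Conditions: NaI, acetone, reflux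
Reagents that add atoms: sodium iodide, [Na+].[I-]
Why: Finkelstein halide exchange, driven by precipitation of NaBr, gives the more reactive primary iodide for the enolate alkylation.

Step 6
Reactants: 8 (3aS,7aS)-hexahydro-3H-spiro[1-benzofuran-4,2'-[1,3]dioxolan]-2-one; 10 5-iodo-2-methylpent-2-ene
Product: 12 (3S,3aS,7aS)-3-(4-methylpent-3-en-1-yl)hexahydro-3H-spiro[1-benzofuran-4,2'-[1,3]dioxolan]-2-one, via lactone lithium enolate 11 (not isolated)
Conditions: LiN(iPr)2, THF, −78 °C; then 10, DMPU, −78 → −20 °C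
Reagents that add atoms: none
Why: Alkylation of a γ-lactone lithium enolate, in which the cis-fused bicycle is attacked on its convex face, anti to the C1–C2 ring bond and the spiroketal, so that C1′ (S) is set with the homoprenyl chain trans to C2 as the target requires.

Step 7
Reactants: 12 (3S,3aS,7aS)-3-(4-methylpent-3-en-1-yl)hexahydro-3H-spiro[1-benzofuran-4,2'-[1,3]dioxolan]-2-one
Product: 13 (6S,7S)-6-[(2S)-1-hydroxy-6-methylhept-5-en-2-yl]-1,4-dioxaspiro[4.5]decan-7-ol
Conditions: LiAlH4, THF, 0 °C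
Reagents that add atoms: none
Why: Hydride reduction of the lactone gives the C2′/C9 diol while the ketal masks C2 and the isolated alkene is inert.

Step 8
Reactants: 13 (6S,7S)-6-[(2S)-1-hydroxy-6-methylhept-5-en-2-yl]-1,4-dioxaspiro[4.5]decan-7-ol
Product: 14 bis-TBS ether of 13 (TBSO on C2′ and on C9)
Conditions: TBSOTf, 2,6-lutidine, CH2Cl2, −78 → 0 °C
Reagents that add atoms: tert-butyldimethylsilyl trifluoromethanesulfonate, CC(C)(C)[Si](C)(C)OS(=O)(=O)C(F)(F)F
Why: Silylation of the primary and the hindered secondary alcohol with the silyl triflate and a hindered base, buffered and cold so that the ketal survives.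

Step 9
Reactants: 14 bis-TBS ether of 13
Product: 15 (2S,3S)-3-(TBSO)-2-[(2S)-1-(TBSO)-6-methylhept-5-en-2-yl]cyclohexan-1-one
Conditions: pyridinium p-toluenesulfonate (cat.), acetone/H2O, 40 °C
Reagents that add atoms: water, O
Why: Mild acid-catalysed hydrolysis of the dioxolane, chosen to spare both TBS ethers and to avoid enolisation towards C1, which would epimerise C1 or eliminate the C9 silyloxy group.

Step 10
Reactants: 15 (2S,3S)-3-(TBSO)-2-[(2S)-1-(TBSO)-6-methylhept-5-en-2-yl]cyclohexan-1-one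
Product: 17 (5S,6S)-5-(TBSO)-6-[(2S)-1-(TBSO)-6-methylhept-5-en-2-yl]cyclohex-2-en-1-one, via lithium enolate 16 (not isolated)
Conditions: LiN(iPr)2, THF, −78 °C; then PhS(Cl)=NtBu, −78 °C
Reagents that add atoms: none
Why: Mukaiyama dehydrogenation, in which kinetic deprotonation takes the C6 methylene and not the hindered C1 methine, the enolate is sulfenylated at C6 and syn elimination at low temperature gives the C6=C7 enone without touching C1 or C9.

Step 11
Reactants: 17 (5S,6S)-5-(TBSO)-6-[(2S)-1-(TBSO)-6-methylhept-5-en-2-yl]cyclohex-2-en-1-one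
Product: 18 {[(3S,5S,6S)-5-(TBSO)-6-[(2S)-1-(TBSO)-6-methylhept-5-en-2-yl]-3-methylcyclohex-1-en-1-yl]oxy}trimethylsilane
Conditions: Me2CuLi (from MeLi and CuI), TMSCl, THF, −78 °C; cold pentane/aq NaHCO3 work-up, used at once
Reagents that add atoms: lithium dimethylcuprate, [Li+].C[Cu-]C; chlorotrimethylsilane, C[Si](C)(C)Cl
Why: TMSCl-accelerated conjugate addition of a lithium dialkylcuprate, in which methyl adds to C7 on the face opposite the cis-disposed C9 silyloxy group and C1 side chain (the usual trans-3,5 outcome for 5-substituted cyclohexenones), setting C7 (S), and in situ O-silylation gives the C2=C6 enol ether as a single regioisomer.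

Step 12
Reactants: 18 {[(3S,5S,6S)-5-(TBSO)-6-[(2S)-1-(TBSO)-6-methylhept-5-en-2-yl]-3-methylcyclohex-1-en-1-yl]oxy}trimethylsilane; 19 ethyl propiolate
Product: 21 ethyl (1Z,3Z,5S,7S,8S)-7-(TBSO)-8-[(2S)-1-(TBSO)-6-methylhept-5-en-2-yl]-5-methyl-1-(trimethylsilyloxy)cycloocta-1,3-diene-2-carboxylate, via siloxycyclobutene 20 (not isolated)
Conditions: EtAlCl2 (1.1 equiv), CH2Cl2, −78 °C; aq NaHCO3 quench; crude 20 in toluene, 80 °C
Reagents that add atoms: none
Why: EtAlCl2 activates ethyl propiolate, the enol ether carbon C6 of 18 adds to the propiolate CH carbon (C4) and the aluminium allenolate closes through its ester-bearing carbon C3 onto the oxocarbenium carbon C2 (4-exo-trig closure of the ring C2–C3–C4–C6), which is the known Lewis acid promoted stepwise [2+2] of silyl enol ethers with propiolates. On warming, the cyclobutene, which carries a donor (OTMS on C2) and an acceptor (ester on C3), undergoes thermal conrotatory 4π electrocyclic cleavage of the former enol ether bond C2–C6, the known two-carbon ring expansion of cycloalkanones; the eight-membered ring is thus formed by scission of the bond shared by the four- and six-membered rings and not by a cyclisation. The first-formed E,Z-diene is strained and should relax to the Z,Z-diene 21 by rotation about the polarised push–pull C2=C3 bond (or by reclosure and reopening), and the C2=C3 geometry is renewed anyway at the enolate stage of step 13. No stereocentre is created: the two bridgehead centres of 20 (C2, C6) are transient, so the facial course of the cycloaddition is irrelevant, and C1, C7, C9 and C1′ are not touched. The step needs C6-to-C4 and C2-to-C3 regiochemistry, secured by the polarity match between the enol ether β-carbon and the ynoate β-carbon, and it needs expansion across C2–C6 and not C1–C2, secured because 18 is a single enol ether regioisomer made by conjugate addition and O-silylation. The trisubstituted side-chain alkene is far less nucleophilic than the enol ether and should not compete for the activated ynoate at −78 °C.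

Step 13
Reactants: 21 ethyl (1Z,3Z,5S,7S,8S)-7-(TBSO)-8-[(2S)-1-(TBSO)-6-methylhept-5-en-2-yl]-5-methyl-1-(trimethylsilyloxy)cycloocta-1,3-diene-2-carboxylate
Product: 23 ethyl (1Z,3Z,5S,7S,8S)-7-(TBSO)-8-[(2S)-1-(TBSO)-6-methylhept-5-en-2-yl]-5-methyl-1-(trifluoromethanesulfonyloxy)cycloocta-1,3-diene-2-carboxylate, via caesium enolate 22 (not isolated)
Conditions: CsF, PhNTf2, 1,2-dimethoxyethane, rt
Reagents that add atoms: N-phenylbis(trifluoromethanesulfonimide), O=S(=O)(N(c1ccccc1)S(=O)(=O)C(F)(F)F)C(F)(F)F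
Why: Fluoride-induced conversion of a silyl enol ether into an enol triflate, in which CsF cleaves only the TMS enol ether (alkyl TBS ethers are stable) and the β-keto ester enolate 22 is sulfonylated on oxygen in an aprotic medium, which avoids migration of the C4=C6 alkene into conjugation.

Step 14
Reactants: 23 ethyl (1Z,3Z,5S,7S,8S)-7-(TBSO)-8-[(2S)-1-(TBSO)-6-methylhept-5-en-2-yl]-5-methyl-1-(trifluoromethanesulfonyloxy)cycloocta-1,3-diene-2-carboxylate; 24 (tributylstannyl)methanol
Product: 26 (4R,5S,7S,8Z)-5-(TBSO)-4-[(2S)-1-(TBSO)-6-methylhept-5-en-2-yl]-7-methyl-4,5,6,7-tetrahydrocycloocta[c]furan-1(3H)-one, via hydroxymethyl ester 25 (not isolated)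
Conditions: Pd(PPh3)4 (cat.), LiCl, 1,4-dioxane, 90 °C
Reagents that add atoms: none
Why: Stille coupling of the enol triflate (zerovalent palladium, chloride-assisted transmetalation) puts CH2OH on C2 cis to the C3 ester, and the γ-hydroxy enoate 25 lactonises to the butenolide with loss of ethanol.

Step 15
Reactants: 26 (4R,5S,7S,8Z)-5-(TBSO)-4-[(2S)-1-(TBSO)-6-methylhept-5-en-2-yl]-7-methyl-4,5,6,7-tetrahydrocycloocta[c]furan-1(3H)-one
Product: 27 (4R,5S,7S,8Z)-5-hydroxy-4-[(2S)-1-hydroxy-6-methylhept-5-en-2-yl]-7-methyl-4,5,6,7-tetrahydrocycloocta[c]furan-1(3H)-one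
Conditions: HF (48% aq), MeCN, 0 °C → rt
Reagents that add atoms: none
Why: Acidic fluoride removes both silyl ethers, and basic fluoride sources are avoided because the γ-hydrogens of the butenolide (including C1–H) are acidic.

Step 16
Reactants: 27 (4R,5S,7S,8Z)-5-hydroxy-4-[(2S)-1-hydroxy-6-methylhept-5-en-2-yl]-7-methyl-4,5,6,7-tetrahydrocycloocta[c]furan-1(3H)-one
Product: 28 (2S)-2-[(4R,5S,7S,8Z)-5-hydroxy-7-methyl-1-oxo-1,3,4,5,6,7-hexahydrocycloocta[c]furan-4-yl]-6-methylhept-5-en-1-yl acetate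
Conditions: Ac2O (1.1 equiv), pyridine, CH2Cl2, 0 °C
Reagents that add atoms: acetic anhydride, CC(=O)OC(C)=O
Why: Selective acylation, since the unhindered primary alcohol reacts much faster than the C9 hydroxyl flanked by the branched C1 centre.

Step 17
Reactants: 28 (2S)-2-[(4R,5S,7S,8Z)-5-hydroxy-7-methyl-1-oxo-1,3,4,5,6,7-hexahydrocycloocta[c]furan-4-yl]-6-methylhept-5-en-1-yl acetate
Product: 29 target CNP0267808.2 (28 with the CH2 group C5 bridging C4 and C6 on the face of the C9 hydroxyl; C1 R, C1′ S, C4 R, C6 R, C7 S, C9 S)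
Conditions: CH2N2 (Et2O solution, added in portions), Pd(OAc)2 (cat.), Et2O/CH2Cl2, 0 °C
Reagents that add atoms: diazomethane, C=[N+]=[N-]
Why: Palladium-catalysed cyclopropanation with diazomethane, which transfers CH2 to the cis-disubstituted, diene-conjugated C4=C6 alkene of the medium ring and leaves the trisubstituted side-chain alkene and the tetrasubstituted butenolide alkene alone (a zinc carbenoid would prefer the electron-rich side-chain alkene), with addition anti to the allylic C7 methyl, on the face of the C9 hydroxyl, setting C4 and C6 (both R).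

**Compound list**

1 | 1,4-dioxaspiro[4.5]dec-6-en-8-one | O=C1C=CC2(CC1)OCCO2 | starting material
2 | (8S)-1,4-dioxaspiro[4.5]dec-6-en-8-ol | O[C@@H]1C=CC2(CC1)OCCO2 | intermediate
3 | N,N-dimethylacetamide dimethyl acetal | COC(C)(OC)N(C)C | starting material
4 | (8S)-8-{[1-(dimethylamino)ethenyl]oxy}-1,4-dioxaspiro[4.5]dec-6-ene (ketene N,O-acetal) | C=C(N(C)C)O[C@@H]1C=CC2(CC1)OCCO2 | intermediate (not isolated)
5 | N,N-dimethyl-2-[(6S)-1,4-dioxaspiro[4.5]dec-7-en-6-yl]acetamide | CN(C)C(=O)C[C@H]1C=CCCC12OCCO2 | intermediate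
6 | iminium lactone iodide (cis-fused, 2-dimethyliminio analogue of 7) | C[N+](C)=C1C[C@H]2[C@@H](O1)[C@H](I)CCC23OCCO3.[I-] | intermediate (not isolated)
7 | (3aS,7R,7aR)-7-iodohexahydro-3H-spiro[1-benzofuran-4,2'-[1,3]dioxolan]-2-one (cis-fused, I trans to O) | O=C1C[C@H]2[C@@H](O1)[C@H](I)CCC23OCCO3 | intermediate
8 | (3aS,7aS)-hexahydro-3H-spiro[1-benzofuran-4,2'-[1,3]dioxolan]-2-one (cis-fused) | O=C1C[C@H]2[C@@H](O1)CCCC23OCCO3 | intermediate
9 | 5-bromo-2-methylpent-2-ene | CC(C)=CCCBr | starting material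
10 | 5-iodo-2-methylpent-2-ene | CC(C)=CCCI | intermediate
11 | lithium enolate of lactone 8 | [Li]OC1=C[C@H]2[C@@H](O1)CCCC23OCCO3 | intermediate (not isolated)
12 | (3S,3aS,7aS)-3-(4-methylpent-3-en-1-yl)hexahydro-3H-spiro[1-benzofuran-4,2'-[1,3]dioxolan]-2-one | O=C1[C@@H](CCC=C(C)C)[C@H]2[C@@H](O1)CCCC23OCCO3 | intermediate
13 | (6S,7S)-6-[(2S)-1-hydroxy-6-methylhept-5-en-2-yl]-1,4-dioxaspiro[4.5]decan-7-ol | OC[C@@H](CCC=C(C)C)[C@H]1[C@@H](O)CCCC12OCCO2 | intermediate
14 | bis-TBS ether of 13 | CC(C)(C)[Si](C)(C)OC[C@@H](CCC=C(C)C)[C@H]1[C@@H](O[Si](C)(C)C(C)(C)C)CCCC12OCCO2 | intermediate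
15 | (2S,3S)-3-(TBSO)-2-[(2S)-1-(TBSO)-6-methylhept-5-en-2-yl]cyclohexan-1-one | CC(C)(C)[Si](C)(C)OC[C@@H](CCC=C(C)C)[C@H]1[C@@H](O[Si](C)(C)C(C)(C)C)CCCC1=O | intermediate
16 | lithium enolate (C2=C6) of 15 | CC(C)(C)[Si](C)(C)OC[C@@H](CCC=C(C)C)[C@H]1[C@@H](O[Si](C)(C)C(C)(C)C)CCC=C1O[Li] | intermediate (not isolated)
17 | (5S,6S)-5-(TBSO)-6-[(2S)-1-(TBSO)-6-methylhept-5-en-2-yl]cyclohex-2-en-1-one | CC(C)(C)[Si](C)(C)OC[C@@H](CCC=C(C)C)[C@H]1[C@@H](O[Si](C)(C)C(C)(C)C)CC=CC1=O | intermediate
18 | {[(3S,5S,6S)-5-(TBSO)-6-[(2S)-1-(TBSO)-6-methylhept-5-en-2-yl]-3-methylcyclohex-1-en-1-yl]oxy}trimethylsilane | CC(C)(C)[Si](C)(C)OC[C@@H](CCC=C(C)C)[C@@H]1C(O[Si](C)(C)C)=C[C@@H](C)C[C@@H]1O[Si](C)(C)C(C)(C)C | intermediate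
19 | ethyl propiolate | C#CC(=O)OCC | starting material
20 | ethyl (2S,3S,5S)-3-(TBSO)-2-[(2S)-1-(TBSO)-6-methylhept-5-en-2-yl]-5-methyl-1-(trimethylsilyloxy)bicyclo[4.2.0]oct-7-ene-8-carboxylate (cis-fused, either bridgehead pair) | CC(C)(C)[Si](C)(C)OC[C@@H](CCC=C(C)C)[C@@H]1C2(O[Si](C)(C)C)C(C(=O)OCC)=CC2[C@@H](C)C[C@@H]1O[Si](C)(C)C(C)(C)C | intermediate (not isolated)
21 | ethyl (1Z,3Z,5S,7S,8S)-7-(TBSO)-8-[(2S)-1-(TBSO)-6-methylhept-5-en-2-yl]-5-methyl-1-(trimethylsilyloxy)cycloocta-1,3-diene-2-carboxylate | CC(C)(C)[Si](C)(C)OC[C@@H](CCC=C(C)C)[C@@H]1/C(O[Si](C)(C)C)=C(C(=O)OCC)\C=C/[C@@H](C)C[C@@H]1O[Si](C)(C)C(C)(C)C | intermediate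
22 | caesium enolate of the C2/C3 β-keto ester (21 with O–Cs in place of OTMS) | CC(C)(C)[Si](C)(C)OC[C@@H](CCC=C(C)C)[C@@H]1/C([O-])=C(C(=O)OCC)\C=C/[C@@H](C)C[C@@H]1O[Si](C)(C)C(C)(C)C.[Cs+] | intermediate (not isolated)
23 | ethyl (1Z,3Z,5S,7S,8S)-7-(TBSO)-8-[(2S)-1-(TBSO)-6-methylhept-5-en-2-yl]-5-methyl-1-(trifluoromethanesulfonyloxy)cycloocta-1,3-diene-2-carboxylate | CC(C)(C)[Si](C)(C)OC[C@@H](CCC=C(C)C)[C@@H]1/C(OS(=O)(=O)C(F)(F)F)=C(C(=O)OCC)\C=C/[C@@H](C)C[C@@H]1O[Si](C)(C)C(C)(C)C | intermediate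
24 | (tributylstannyl)methanol | CCCC[Sn](CCCC)(CCCC)CO | starting material
25 | 1-(hydroxymethyl) analogue of 23 (CH2OH on C2 in place of the triflate) | CC(C)(C)[Si](C)(C)OC[C@@H](CCC=C(C)C)[C@@H]1/C(CO)=C(C(=O)OCC)\C=C/[C@@H](C)C[C@@H]1O[Si](C)(C)C(C)(C)C | intermediate (not isolated)
26 | (4R,5S,7S,8Z)-5-(TBSO)-4-[(2S)-1-(TBSO)-6-methylhept-5-en-2-yl]-7-methyl-4,5,6,7-tetrahydrocycloocta[c]furan-1(3H)-one | CC(C)(C)[Si](C)(C)OC[C@@H](CCC=C(C)C)[C@@H]1C2=C(C(=O)OC2)/C=C\[C@@H](C)C[C@@H]1O[Si](C)(C)C(C)(C)C | intermediate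
27 | (4R,5S,7S,8Z)-5-hydroxy-4-[(2S)-1-hydroxy-6-methylhept-5-en-2-yl]-7-methyl-4,5,6,7-tetrahydrocycloocta[c]furan-1(3H)-one | OC[C@@H](CCC=C(C)C)[C@@H]1C2=C(C(=O)OC2)/C=C\[C@@H](C)C[C@@H]1O | intermediate
28 | (2S)-2-[(4R,5S,7S,8Z)-5-hydroxy-7-methyl-1-oxo-1,3,4,5,6,7-hexahydrocycloocta[c]furan-4-yl]-6-methylhept-5-en-1-yl acetate | CC(=O)OC[C@@H](CCC=C(C)C)[C@@H]1C2=C(C(=O)OC2)/C=C\[C@@H](C)C[C@@H]1O | intermediate
29 | CNP0267808.2 (C1 R, C1′ S, C4 R, C6 R, C7 S, C9 S) | CC(=O)OC[C@@H](CCC=C(C)C)[C@@H]1C2=C(C(=O)OC2)[C@@H]2C[C@@H]2[C@@H](C)C[C@@H]1O | target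

**Step count and risks**

Total step count: 17. Longest linear sequence: 16 steps (1 → 29 through steps 1–4 and 6–17; step 5 is the side branch).

Most likely to fail:

1. Step 12 (key step). The aluminium-bound zwitterion may be desilylated before it closes, giving an open-chain Michael adduct. The cyclobutene may also open to the strained E,Z-diene with the trans bond at C4=C6, which reverts or undergoes hydrogen shifts instead of relaxing to the Z,Z-diene. Fallback: the same two bonds are made through the enamine variant of the ring expansion, which needs no Lewis acid. Setting out from 18, mild hydrolysis (AcOH, THF/H2O, 0 °C) gives the methyl ketone F1. Pyrrolidine with molecular sieves in benzene gives the less substituted enamine F2 (C2=C6, away from the substituted C1). Ethyl propiolate (19) in Et2O at room temperature adds C6 to its CH carbon, the zwitterion closes on the iminium carbon C2, and the aminocyclobutene opens spontaneously to the eight-membered dienamine ester F3. Hydrolysis with aqueous AcOH/NaOAc gives the β-keto ester F4, and NaH/PhNTf2 in THF converts it into enol triflate 23, where the route is rejoined.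

2. Step 17. Methylene transfer to the hindered ring alkene may be slow, so that diazomethane is consumed unproductively, or facial selectivity may be poor because the palladium carbene is guided by sterics alone. Fallback: a hydroxyl-directed zinc carbenoid. Setting out from 28, the C9 hydroxyl is converted into its ethylzinc alkoxide (Et2Zn, 1.0 equiv, CH2Cl2, −20 °C) and a limited amount of Zn(CH2I)2 (from Et2Zn and CH2I2) is added. Delivery from the C9 oxygen, on the face opposite the C7 methyl, should outrun intermolecular attack on the side-chain alkene. The product is the target 29 itself (F0, no new compound).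

3. Step 6. Substitution at the unactivated homoallylic iodide may be slow, with E2 elimination of 10 to a diene and proton transfer that returns 8. Fallback: the chain is built in stages from a reactive electrophile. Setting out from 8, enolate 11 is alkylated with allyl bromide (same convex-face attack) to give the allyl lactone F5. 9-BBN hydroboration with NaBO3 oxidation gives the primary alcohol F6, and Dess–Martin periodinane gives the aldehyde F7. Wittig reaction with isopropylidenetriphenylphosphorane (from isopropyltriphenylphosphonium iodide and n-BuLi, THF, −78 °C) gives 12, where the route is rejoined.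

**Further compounds**

F1 | step 12 | (2S,3S,5S)-3-(TBSO)-2-[(2S)-1-(TBSO)-6-methylhept-5-en-2-yl]-5-methylcyclohexan-1-one | CC(C)(C)[Si](C)(C)OC[C@@H](CCC=C(C)C)[C@@H]1C(=O)C[C@@H](C)C[C@@H]1O[Si](C)(C)C(C)(C)C
F2 | step 12 | pyrrolidine enamine of F1 (C2=C6) | CC(C)(C)[Si](C)(C)OC[C@@H](CCC=C(C)C)[C@@H]1C(N2CCCC2)=C[C@@H](C)C[C@@H]1O[Si](C)(C)C(C)(C)C
F3 | step 12 | eight-membered dienamine ester (21 with pyrrolidin-1-yl in place of OTMS) | CC(C)(C)[Si](C)(C)OC[C@@H](CCC=C(C)C)[C@@H]1/C(N2CCCC2)=C(C(=O)OCC)\C=C/[C@@H](C)C[C@@H]1O[Si](C)(C)C(C)(C)C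
F4 | step 12 | eight-membered β-keto ester (C2 ketone, C3 ester, C4=C6 Z; drawn as keto form) | CC(C)(C)[Si](C)(C)OC[C@@H](CCC=C(C)C)[C@@H]1C(=O)C(C(=O)OCC)/C=C\[C@@H](C)C[C@@H]1O[Si](C)(C)C(C)(C)C
F0 | step 17 | none | none
F5 | step 6 | (3S,3aS,7aS)-3-(prop-2-en-1-yl)hexahydro-3H-spiro[1-benzofuran-4,2'-[1,3]dioxolan]-2-one | O=C1[C@@H](CC=C)[C@H]2[C@@H](O1)CCCC23OCCO3
F6 | step 6 | (3S,3aS,7aS)-3-(3-hydroxypropyl)hexahydro-3H-spiro[1-benzofuran-4,2'-[1,3]dioxolan]-2-one | O=C1[C@@H](CCCO)[C@H]2[C@@H](O1)CCCC23OCCO3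
F7 | step 6 | (3S,3aS,7aS)-3-(3-oxopropyl)hexahydro-3H-spiro[1-benzofuran-4,2'-[1,3]dioxolan]-2-one | O=C1[C@@H](CCC=O)[C@H]2[C@@H](O1)CCCC23OCCO3
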